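## The problem

- The target is an open-chain array on a 1,2,4-trisubstituted benzene ring: a free phenol, a benzylic CH2O–2-methylbutanoate, and para to the latter a fully substituted carbinol carbon. That carbon carries a tertiary hydroxyl and two CH2O arms, one acetylated and one angeloylated. No ring has to be made, so the work lies in building the carbinol on the arene and in telling its two arms apart.
- There are two stereocentres, the (R)-carbinol and the (R)-α-carbon of the 2-methylbutanoate. They sit on opposite sides of the ring and cannot control each other; the second is bought as (R)-2-methylbutanoic acid and attached late.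
- The carbinol carbon is stereogenic only because its two hydroxymethyl arms bear different acyl groups. Its configuration must be created while the arms are chemically distinct, and it is lost whenever an acyl group migrates from one arm to the other across the tertiary hydroxyl.
- The angelate isomerises from Z to E when its acyl group is activated carelessly and is destroyed by ozone or hydrogenation. Three different esters exclude alkoxide, hydride and hydrogenolysis late in the route.
- The tertiary benzylic alcohol ortho to the phenol can ionise, or be bridged to the phenol oxygen, under strong acid.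
- The enabling feature is the unit aryl–C(OH)–CH2O. A tertiary C–O bond beside a CH2–O bond is what remains when a 2-aryl-2-vinyloxirane is opened by an oxygen nucleophile at its substituted allylic carbon, and the vinyl group left behind is a latent second hydroxymethyl arm.

## Retrosynthesis

**End game (23 ⇐ 21 ⇐ 19 + 20 ⇐ 18).** The phenol O–CH2 bond of the methoxymethyl acetal is cut first (23 to 21, through the silylated 22 in the flask), then the benzylic ester C–O bond (21 to alcohol 19 and acid 20), then the Si–O bond (19 to 18). The phenol is freed last because a free phenol would compete in every acylation. The 2-methylbutanoate goes on one step earlier so that its α-stereocentre sees one mild coupling and no base. Compound 18 has one stereocentre fewer; the forward steps must be non-basic and must not activate the carbinol.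

**The two arms (18 ⇐ 15 + 16; 15 ⇐ 14 ⇐ 13; 13 ⇐ 12).** The angelate O–acyl bond is cut to alcohol 15 and angelic acid 16 (activated as 17). The CH2OH of 15 is traced through aldehyde 14 to the vinyl group of 13 by C=C cleavage, and the acetate is cut to diol 12. The order is forced: an angelate would not survive ozone, so it follows the cleavage; the acetate goes on while the other arm is still a vinyl group, when no acyl shift can affect the centre. Masking the first arm with a silyl group instead costs two steps and is kept as a reserve. Diol 12 has one stereocentre and no acyl groups; the forward steps need an alkoxide-free reduction and a geometry-preserving acylation.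

**Key disconnection (12 ⇐ 11 ⇐ 10).** The tertiary C–O bond of 12 is cut, its oxygen traced through carbonate half ester 11 to hydrogencarbonate, giving racemic oxirane 10. Against the neighbouring cuts (aryl–C, C–CH2, or an O–acyl bond of a prochiral triol) this one sets the stereocentre by a catalyst-controlled, enantioconvergent reaction on a racemate. The ring position is fixed beforehand, and the two arms produced (vinyl and CH2OH) cannot interconvert. Oxirane 10 has no defined stereocentre. The forward reaction must attack the fully substituted allyl terminus and must equilibrate the allyl complexes faster than it captures them.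

**Oxirane (10 ⇐ 9 ⇐ 8).** The oxirane C–O bond is cut to chlorohydrin 9 and the C–vinyl bond of 9 to α-chloro ketone 8. This is preferred to methylene transfer onto an aryl vinyl ketone (polymerisable, prone to conjugate addition) and to peracid epoxidation of a 2-aryl diene (no regiocontrol, acid with an acid-labile product). Ketone 8 is achiral; the forward steps need 1,2-addition without enolisation and an acid-free closure.

**Aryl–carbonyl bond (8 ⇐ 7 ⇐ 6 + 5; 6 ⇐ 4).** The bond from the ring to the carbonyl carbon is cut, via chelate 7, to aryllithium 6 and amide 5; 6 comes from bromide 4. A Friedel–Crafts chloroacetylation of the phenol would not place the side chain cleanly ortho to oxygen. The bromine of 4 marks the position unambiguously. The forward acylation must stop at the ketone.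

**Arene (4 ⇐ 3 ⇐ 2 ⇐ 1).** Only protecting-group and oxidation-level changes separate 4 from commercial 1. The phenol is carried as a methoxymethyl ether because it must survive and stabilise the ortho-lithio species. The benzylic oxygen is carried as a triisopropylsilyl ether, removable by fluoride beside esters.

## Roads not taken

**Alternative 1:** ortho Friedel–Crafts union of a phenol with an alkoxypyruvate.
- Cut: the aryl–carbinol C–C bond.
- Forward key step: 3-({[tri(propan-2-yl)silyl]oxy}methyl)phenol A1 adds through its free ortho carbon to the ketone of ethyl 3-[(4-methoxyphenyl)methoxy]-2-oxopropanoate A2 under Ti(OiPr)4 and enantiopure BINOL, giving hydroxy ester A3.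
- Merits: convergent, no organolithium and no halogen. The two arms of A3 differ as ester and benzyl-type ether, so they cannot exchange. Because no ozonolysis is needed, the slow-migrating angelate could go on before the acetate; this is a real advantage over the chosen plan.
- Weak points: this hydroxyalkylation is established for very electrophilic carbonyl partners and electron-rich phenols, whereas A2 is a less electrophilic, enolisable ketone and A1 has one activating hydroxyl. A1 offers two ortho positions and a para position. The catalyst must distinguish CO2Et from CH2OAr-type substituents of similar size. The phenol of A3 still needs protection before the acylations.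
- Comparison: shorter if it works. The chosen plan sets against it a fixed ring position and an enantio-determining step precedented for this kind of carbinol.

**Alternative 2:** hydroxymethylation of a mandelic-type dioxolanone enolate.
- Cut: the bond from the carbinol carbon to the future angelate CH2.
- Forward key step: the lithium enolate (LiN(i-Pr)2) of cis-dioxolanone A4 adds to formaldehyde anti to tert-butyl, giving hydroxymethyl dioxolanone A5.
- Merits: facial selectivity is substrate-controlled and reliable. Diastereomers can be purified, so enantiopurity does not depend on a catalyst. The arms of A5 differ in oxidation level. The allyl ether on the phenol comes off at the end under neutral conditions with zerovalent palladium, milder than the acetal cleavage the chosen plan needs (an allyl ether is excluded there by the palladium step and by ozone).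
- Weak points: A4 must first be made enantiopure, which needs an asymmetric step or resolution of its own plus a cis-selective acetalisation. The ortho-substituted aryl enolate is stabilised and hindered. Monomeric formaldehyde is awkward. Opening the lactone acetal needs hydride, so the new CH2OH must be masked, then unmasked and angeloylated after acetylation; this adds steps and still passes through a migration-prone monoester.
- Comparison: more predictable stereochemistry, clearly longer. The chosen plan creates chirality once, from a racemate.

**Alternative 3:** lipase desymmetrisation of a prochiral aryl glycerol.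
- Cut: the O–acetyl bond.
- Forward key step: a lipase with vinyl acetate acetylates one enantiotopic hydroxymethyl group of triol A6, giving monoacetate A7.
- Merits: the shortest route. A6 is achiral and easily made. The stereo-determining step installs an ester of the target, the catalyst is cheap, and the allyl ether end game is available.
- Weak points: recognition of enantiotopic CH2OH groups on a fully substituted carbon bearing a hydroxyl and an ortho-substituted aryl group is not predictable. Acylation of both arms competes. The sense of induction must be found by screening. A7 can racemise by acetyl migration during the slow enzymatic reaction.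
- Comparison: with a selective enzyme this road would be shorter and cheaper. The chosen plan passes through the analogous monoacetate 15 and shares that weakness. It sets against it that the stereocentre is created in 12, where the arms are vinyl and CH2OH and cannot interconvert, so the enantiomeric purity can be assayed and upgraded before the sensitive stage, and the absolute sense is chosen by the handedness of the ligand.

Key step: step 7

Assumption: the (R,R)-diphosphine is taken to give (R)-12 by transfer of the facial sense known for 2-alkyl-2-vinyloxiranes (the CIP letter changes because aryl outranks vinyl, whereas alkyl does not). If the first sample shows the other sense, the (S,S)-ligand is used with no other change.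

Abbreviation in names: Ar = 2-(methoxymethoxy)-4-({[tri(propan-2-yl)silyl]oxy}methyl)phenyl.

## Route

Step 1
Reactants: 1 methyl 4-bromo-3-hydroxybenzoate
Product: 2 methyl 4-bromo-3-(methoxymethoxy)benzoate
Conditions: MOMCl, i-Pr2NEt, CH2Cl2, 0 °C to rt
Reagents that add atoms: chloromethyl methyl ether (MOMCl), COCCl
Why: O-Alkylation of the phenol (made more acidic by the ortho bromine and para ester) with the chloromethyl ether under amine base; the methoxymethyl acetal tolerates and stabilises the ortho-lithio species of step 4, where an aryl silyl ether would undergo a retro-Brook silyl shift.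

Step 2
Reactants: 2 methyl 4-bromo-3-(methoxymethoxy)benzoate
Product: 3 [4-bromo-3-(methoxymethoxy)phenyl]methanol
Conditions: i-Bu2AlH (2.5 equiv), CH2Cl2, −78 to 0 °C; aqueous potassium sodium tartrate
Reagents that add atoms: none
Why: Hydride reduction of the methyl ester to the primary benzylic alcohol; the aryl bromide and the acetal are inert to i-Bu2AlH at or below 0 °C.

Step 3
Reactants: 3 [4-bromo-3-(methoxymethoxy)phenyl]methanol
Product: 4 {[4-bromo-3-(methoxymethoxy)phenyl]methoxy}tri(propan-2-yl)silane
Conditions: i-Pr3SiCl, imidazole, DMF, rt
Reagents that add atoms: chlorotri(propan-2-yl)silane, CC(C)[Si](Cl)(C(C)C)C(C)C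
Why: Silylation of an unhindered primary alcohol by the silyl chloride–imidazole method; the triisopropylsilyl ether withstands butyllithium, the Grignard reagent, NaH, ozone and acylations and is later removed by fluoride without touching esters.

Step 4
Reactants: 4 {[4-bromo-3-(methoxymethoxy)phenyl]methoxy}tri(propan-2-yl)silane; 5 2-chloro-N-methoxy-N-methylacetamide
Product: 8 2-chloro-1-[Ar]ethan-1-one, via aryllithium 6 (not isolated), via lithium hemiaminal chelate 7 (not isolated)
Conditions: n-BuLi, THF, −78 °C; then 5, −78 to −20 °C; aqueous NH4Cl
Reagents that add atoms: none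
Why: Bromine–lithium exchange is faster than attack on the acetal or silyl ether and gives aryllithium 6, stabilised by the ortho methoxymethoxy group; acylation by the N-methoxy-N-methylamide (Weinreb ketone synthesis) stops at the chelated tetrahedral adduct 7, which collapses to the α-chloro ketone only on aqueous work-up, so no second addition occurs.

Step 5
Reactants: 8 2-chloro-1-[Ar]ethan-1-one
Product: 9 racemic 1-chloro-2-[Ar]but-3-en-2-ol
Conditions: CH2=CHMgBr, THF, −78 to −40 °C; aqueous NH4Cl
Reagents that add atoms: vinylmagnesium bromide, C=C[Mg]Br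
Why: 1,2-Addition of the vinyl Grignard reagent to the aryl ketone, activated by the α-chlorine and by chelation to the ortho acetal oxygen; at low temperature the magnesium alkoxide neither closes nor rearranges, and a racemic tertiary alcohol is all the next two steps require.

Step 6
Reactants: 9 racemic 1-chloro-2-[Ar]but-3-en-2-ol
Product: 10 racemic 2-ethenyl-2-[Ar]oxirane
Conditions: NaH, THF, 0 °C to rt; filtration through Et3N-deactivated silica
Reagents that add atoms: none
Why: Intramolecular Williamson etherification in which the sodium alkoxide displaces the neighbouring primary chloride (3-exo-tet), the classical chlorohydrin route to 2-substituted 2-vinyloxiranes; aprotic, acid-free handling protects the benzylic, allylic epoxide from solvolysis and Meinwald rearrangement.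

Step 7
Reactants: 10 racemic 2-ethenyl-2-[Ar]oxirane
Product: 12 (2R)-2-[Ar]but-3-ene-1,2-diol, via sodium carbonate half ester 11 (not isolated)
Conditions: Pd2(dba)3·CHCl3 (1 mol %), (R,R)-N,N′-(cyclohexane-1,2-diyl)bis[2-(diphenylphosphanyl)benzamide] (3 mol %), Et3B (2 mol %), NaHCO3 (1.5 equiv), CH2Cl2/H2O, rt
Reagents that add atoms: sodium hydrogencarbonate, [Na+].OC([O-])=O
Why: Zerovalent palladium carrying the C2-symmetric diphosphine ionises the allylic C–O bond of either enantiomer of 10 with inversion, giving diastereomeric π-allyl complexes of divalent palladium that bear a primary alkoxide. Et3B binds this alkoxide, and the complexes interconvert by π–σ–π isomerisation through the unsubstituted CH2 terminus faster than they are captured, so both enantiomers of 10 drain through one reactive complex (dynamic kinetic asymmetric transformation). Hydrogencarbonate held on boron attacks the adjacent fully substituted terminus anti to palladium to give the carbonate half ester 11, which loses CO2 and leaves the tertiary alcohol beside the primary one. The closest known reactions are this palladium–borane hydrogencarbonate addition to 2-alkyl-2-vinyloxiranes and the palladium-catalysed asymmetric hydration of 4-aryl-4-vinyl-1,3-dioxolan-2-ones, which pass through the same kind of aryl-substituted alkoxy allyl complex. No ring closes; the oxirane opens, and one C–O bond and one stereocentre are formed. The (R) configuration is controlled by the ligand alone, because the only stereocentre of the racemic substrate is erased on ionisation. The step needs branched rather than linear attack, secured by boron-tethered delivery next to the alkoxide and by the positive charge that the alkoxyaryl group localises on the substituted terminus, and it needs capture to outrun β-hydride elimination, which intramolecular delivery favours. The diol cannot re-ionise under these conditions, so the enantiomeric purity is fixed and can be assayed on a compound whose two arms cannot interconvert.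

Step 8
Reactants: 12 (2R)-2-[Ar]but-3-ene-1,2-diol
Product: 13 (2R)-2-hydroxy-2-[Ar]but-3-en-1-yl acetate
Conditions: Ac2O, pyridine, CH2Cl2, 0 °C
Reagents that add atoms: acetic anhydride, CC(=O)OC(C)=O
Why: Acylation of the primary hydroxyl is far faster than that of the hindered tertiary benzylic one, and the second arm is still a vinyl group, so the ester cannot migrate to a position that would affect the configuration.

Step 9
Reactants: 13 (2R)-2-hydroxy-2-[Ar]but-3-en-1-yl acetate
Product: 15 (2S)-2,3-dihydroxy-2-[Ar]propyl acetate, via hydroxy aldehyde 14 (not isolated)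
Conditions: O3, CH2Cl2/MeOH, −78 °C (Sudan Red 7B end point); Me2S, −78 °C to rt; then NaBH(OAc)3, AcOH, CH2Cl2, 0 °C
Reagents that add atoms: ozone, [O-][O+]=O
Why: Ozonolysis of the monosubstituted alkene (Criegee mechanism, methanol trapping the formaldehyde oxide, the dye sparing the electron-rich arene) and Me2S reduction give the non-enolisable α-hydroxy aldehyde 14, which NaBH(OAc)3 reduces at once by hydride delivery from boron bound to the neighbouring hydroxyl. The weakly acidic, alkoxide-free medium is chosen so that neither acetyl migration between the two primary oxygens, which would racemise 15, nor α-ketol rearrangement of 14 competes; the stereocentre is untouched and only its CIP letter changes.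

Step 10
Reactants: 15 (2S)-2,3-dihydroxy-2-[Ar]propyl acetate; 16 angelic acid [(2Z)-2-methylbut-2-enoic acid]
Product: 18 (2R)-3-(acetyloxy)-2-hydroxy-2-[Ar]propyl (2Z)-2-methylbut-2-enoate, via mixed anhydride 17 (not isolated)
Conditions: 16, 2,4,6-Cl3C6H2COCl, Et3N, toluene, rt; then 15, toluene, rt to 60 °C
Reagents that add atoms: none
Why: Esterification through mixed anhydride 17 (Yamaguchi-type activation) run without 4-(dimethylamino)pyridine, the protocol that preserves the Z geometry because no acylpyridinium species that could isomerise is formed; the alcohol attacks the less hindered angeloyl carbonyl. Only the primary hydroxyl reacts, and once both arms are acylated the configuration can no longer be lost by acyl migration.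

Step 11
Reactants: 18 (2R)-3-(acetyloxy)-2-hydroxy-2-[Ar]propyl (2Z)-2-methylbut-2-enoate
Product: 19 (2R)-3-(acetyloxy)-2-hydroxy-2-[4-(hydroxymethyl)-2-(methoxymethoxy)phenyl]propyl (2Z)-2-methylbut-2-enoate
Conditions: HF·pyridine, pyridine, THF, 0 °C to rt
Reagents that add atoms: none
Why: Fluoride-driven cleavage of the Si–O bond; pyridine-buffered HF is neither basic enough to move or cleave the acyl groups nor acidic enough to ionise the carbinol or open the methoxymethyl acetal.

Step 12
Reactants: 19 (2R)-3-(acetyloxy)-2-hydroxy-2-[4-(hydroxymethyl)-2-(methoxymethoxy)phenyl]propyl (2Z)-2-methylbut-2-enoate; 20 (2R)-2-methylbutanoic acid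
Product: 21 {4-[(2R)-1-(acetyloxy)-2-hydroxy-3-{[(2Z)-2-methylbut-2-enoyl]oxy}propan-2-yl]-3-(methoxymethoxy)phenyl}methyl (2R)-2-methylbutanoate
Conditions: EDC·HCl, DMAP (0.1 equiv), CH2Cl2, 0 °C to rt
Reagents that add atoms: none
Why: Steglich esterification of the unhindered benzylic alcohol; the tertiary hydroxyl does not react, and with catalytic DMAP at 0 °C the α-stereocentre of a simple α-branched acid, which carries no activating group, should not epimerise.

Step 13
Reactants: 21 {4-[(2R)-1-(acetyloxy)-2-hydroxy-3-{[(2Z)-2-methylbut-2-enoyl]oxy}propan-2-yl]-3-(methoxymethoxy)phenyl}methyl (2R)-2-methylbutanoate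
Product: 23 {4-[(2R)-1-(acetyloxy)-2-hydroxy-3-{[(2Z)-2-methylbut-2-enoyl]oxy}propan-2-yl]-3-hydroxyphenyl}methyl (2R)-2-methylbutanoate (CNP0197977.1), via bis(trimethylsilyl) ether 22 (not isolated)
Conditions: Me3SiOSO2CF3 (4 equiv), 2,2′-bipyridyl (6 equiv), MeCN, 0 °C to rt; then H2O, dilute aqueous citric acid/THF, 0 °C
Reagents that add atoms: none
Why: The silyl triflate–bipyridyl complex cleaves aromatic methoxymethyl ethers at the aryl O–CH2 bond, passing the methoxymethyl group to pyridine nitrogen and giving the aryl silyl ether, so no oxocarbenium ion is formed on the phenol oxygen that the neighbouring tertiary hydroxyl could trap; excess reagent silylates that hydroxyl in the flask (22). Mild aqueous acid then hydrolyses both Si–O bonds, while the three esters, the Z alkene and the benzylic carbinol lie outside the reach of this weakly Lewis acidic, non-protic reagent.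

## Compound list

1 | methyl 4-bromo-3-hydroxybenzoate | COC(=O)c1ccc(Br)c(O)c1 | starting material
2 | methyl 4-bromo-3-(methoxymethoxy)benzoate | COCOc1cc(C(=O)OC)ccc1Br | intermediate
3 | [4-bromo-3-(methoxymethoxy)phenyl]methanol | COCOc1cc(CO)ccc1Br | intermediate
4 | {[4-bromo-3-(methoxymethoxy)phenyl]methoxy}tri(propan-2-yl)silane | COCOc1cc(CO[Si](C(C)C)(C(C)C)C(C)C)ccc1Br | intermediate
5 | 2-chloro-N-methoxy-N-methylacetamide | CON(C)C(=O)CCl | starting material
6 | [2-(methoxymethoxy)-4-({[tri(propan-2-yl)silyl]oxy}methyl)phenyl]lithium | [Li]c1ccc(CO[Si](C(C)C)(C(C)C)C(C)C)cc1OCOC | intermediate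
7 | lithium 2-chloro-1-[methoxy(methyl)amino]-1-[2-(methoxymethoxy)-4-({[tri(propan-2-yl)silyl]oxy}methyl)phenyl]ethan-1-olate (racemic tetrahedral chelate) | [Li]OC(CCl)(N(C)OC)c1ccc(CO[Si](C(C)C)(C(C)C)C(C)C)cc1OCOC | intermediate
8 | 2-chloro-1-[2-(methoxymethoxy)-4-({[tri(propan-2-yl)silyl]oxy}methyl)phenyl]ethan-1-one | O=C(CCl)c1ccc(CO[Si](C(C)C)(C(C)C)C(C)C)cc1OCOC | intermediate
9 | racemic 1-chloro-2-[2-(methoxymethoxy)-4-({[tri(propan-2-yl)silyl]oxy}methyl)phenyl]but-3-en-2-ol | C=CC(O)(CCl)c1ccc(CO[Si](C(C)C)(C(C)C)C(C)C)cc1OCOC | intermediate
10 | racemic 2-ethenyl-2-[2-(methoxymethoxy)-4-({[tri(propan-2-yl)silyl]oxy}methyl)phenyl]oxirane | C=CC1(CO1)c1ccc(CO[Si](C(C)C)(C(C)C)C(C)C)cc1OCOC | intermediate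
11 | sodium (2R)-1-hydroxy-2-[2-(methoxymethoxy)-4-({[tri(propan-2-yl)silyl]oxy}methyl)phenyl]but-3-en-2-yl carbonate | C=C[C@](OC(=O)[O-])(CO)c1ccc(CO[Si](C(C)C)(C(C)C)C(C)C)cc1OCOC.[Na+] | intermediate
12 | (2R)-2-[2-(methoxymethoxy)-4-({[tri(propan-2-yl)silyl]oxy}methyl)phenyl]but-3-ene-1,2-diol | C=C[C@](O)(CO)c1ccc(CO[Si](C(C)C)(C(C)C)C(C)C)cc1OCOC | intermediate
13 | (2R)-2-hydroxy-2-[2-(methoxymethoxy)-4-({[tri(propan-2-yl)silyl]oxy}methyl)phenyl]but-3-en-1-yl acetate | C=C[C@](O)(COC(C)=O)c1ccc(CO[Si](C(C)C)(C(C)C)C(C)C)cc1OCOC | intermediate
14 | (2R)-2-hydroxy-2-[2-(methoxymethoxy)-4-({[tri(propan-2-yl)silyl]oxy}methyl)phenyl]-3-oxopropyl acetate | O=C[C@](O)(COC(C)=O)c1ccc(CO[Si](C(C)C)(C(C)C)C(C)C)cc1OCOC | intermediate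
15 | (2S)-2,3-dihydroxy-2-[2-(methoxymethoxy)-4-({[tri(propan-2-yl)silyl]oxy}methyl)phenyl]propyl acetate | OC[C@](O)(COC(C)=O)c1ccc(CO[Si](C(C)C)(C(C)C)C(C)C)cc1OCOC | intermediate
16 | angelic acid, (2Z)-2-methylbut-2-enoic acid | C/C=C(/C)C(=O)O | starting material
17 | (2Z)-2-methylbut-2-enoic 2,4,6-trichlorobenzoic anhydride | C/C=C(/C)C(=O)OC(=O)c1c(Cl)cc(Cl)cc1Cl | intermediate
18 | (2R)-3-(acetyloxy)-2-hydroxy-2-[2-(methoxymethoxy)-4-({[tri(propan-2-yl)silyl]oxy}methyl)phenyl]propyl (2Z)-2-methylbut-2-enoate | C/C=C(/C)C(=O)OC[C@](O)(COC(C)=O)c1ccc(CO[Si](C(C)C)(C(C)C)C(C)C)cc1OCOC | intermediate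
19 | (2R)-3-(acetyloxy)-2-hydroxy-2-[4-(hydroxymethyl)-2-(methoxymethoxy)phenyl]propyl (2Z)-2-methylbut-2-enoate | C/C=C(/C)C(=O)OC[C@](O)(COC(C)=O)c1ccc(CO)cc1OCOC | intermediate
20 | (2R)-2-methylbutanoic acid | OC(=O)[C@H](C)CC | starting material
21 | {4-[(2R)-1-(acetyloxy)-2-hydroxy-3-{[(2Z)-2-methylbut-2-enoyl]oxy}propan-2-yl]-3-(methoxymethoxy)phenyl}methyl (2R)-2-methylbutanoate | C/C=C(/C)C(=O)OC[C@](O)(COC(C)=O)c1ccc(COC(=O)[C@H](C)CC)cc1OCOC | intermediate
22 | {4-[(2R)-1-(acetyloxy)-3-{[(2Z)-2-methylbut-2-enoyl]oxy}-2-[(trimethylsilyl)oxy]propan-2-yl]-3-[(trimethylsilyl)oxy]phenyl}methyl (2R)-2-methylbutanoate | C/C=C(/C)C(=O)OC[C@](O[Si](C)(C)C)(COC(C)=O)c1ccc(COC(=O)[C@H](C)CC)cc1O[Si](C)(C)C | intermediate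
23 | {4-[(2R)-1-(acetyloxy)-2-hydroxy-3-{[(2Z)-2-methylbut-2-enoyl]oxy}propan-2-yl]-3-hydroxyphenyl}methyl (2R)-2-methylbutanoate | C/C=C(/C)C(=O)OC[C@](O)(COC(C)=O)c1ccc(COC(=O)[C@H](C)CC)cc1O | target

## Step count and least certain steps

Total: 13 steps. Longest linear sequence: 13 steps (1 to 23); 5, 16 and 20 are bought and enter in steps 4, 10 and 12.

**Step 7 (key step).**
- What may go wrong: the ortho-substituted aryl group may crowd the ligand pocket or slow the equilibration of the allyl complexes relative to capture, lowering enantioselectivity. Attack at the unsubstituted terminus, β-hydride elimination from the allyl complex, or acid-type rearrangement of 10 before it meets the catalyst may compete.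
- Fallback: it sets out from racemic 10. CO2 (1 atm) with catalytic Pd(PPh3)4 in THF inserts into the allylic C–O bond and gives racemic 4-ethenyl-4-[Ar]-1,3-dioxolan-2-one F1, a bench-stable surrogate of the epoxide. Decarboxylative asymmetric allylic substitution of F1 with water (Pd2(dba)3·CHCl3, a BINOL-derived phosphoramidite, Et3B co-catalyst, THF/H2O), the variant developed for 4-aryl substrates, comes back to the route at 12. Electrophile, oxygen donor and ligand class all change.

**Step 9.**
- What may go wrong: acetyl migration from one primary oxygen to the other across the tertiary hydroxyl once the second arm is unmasked (loss of enantiomeric purity); α-ketol shift of 14; over-oxidation of the arene by ozone.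
- Fallback: it sets out from 12. Et3SiCl and imidazole at −20 °C give the primary silyl ether (2R)-2-[Ar]-1-[(triethylsilyl)oxy]but-3-en-2-ol F2. Ozonolysis with direct NaBH4 reduction, now harmless because no acyl group is present, gives (2S)-2-[Ar]-3-[(triethylsilyl)oxy]propane-1,2-diol F3. Angeloylation as in step 10, if necessary at 80 °C, gives (2S)-2-hydroxy-2-[Ar]-3-[(triethylsilyl)oxy]propyl (2Z)-2-methylbut-2-enoate F4. Pyridinium p-toluenesulfonate in MeOH removes the triethylsilyl group beside the triisopropylsilyl ether and gives (2R)-2,3-dihydroxy-2-[Ar]propyl (2Z)-2-methylbut-2-enoate F5, in which the free arm is flanked by the slow-migrating angelate. Immediate acetylation (Ac2O, pyridine, 0 °C) comes back at 18, at the cost of two steps.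

**Step 10.**
- What may go wrong: Z-to-E isomerisation of the activated 2-methylbut-2-enoyl unit; slow acylation of the neopentyl-type hydroxyl, which would leave time for the acetyl migration described under step 9.
- Fallback: it sets out from 15. Carbodiimide coupling (EDC·HCl, catalytic DMAP, 0 °C) with 2-[bis(2,2,2-trifluoroethoxy)phosphoryl]propanoic acid gives (2R)-3-(acetyloxy)-2-hydroxy-2-[Ar]propyl 2-[bis(2,2,2-trifluoroethoxy)phosphoryl]propanoate F6. Still–Gennari olefination of F6 (KN(SiMe3)2, 18-crown-6, THF, −78 °C, acetaldehyde) builds the Z trisubstituted alkene on the ester and comes back at 18. The geometry is then set by the olefination, not by the survival of an activated angeloyl species.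

**Step 13.**
- What may go wrong: transfer of the methylene unit to the neighbouring tertiary hydroxyl; ionisation at the benzylic carbinol with acyl shift; sluggish hydrolysis of the hindered tertiary silyl ether, which would force stronger acid.
- Fallback: it sets out from 21. Et3SiOSO2CF3 and 2,2′-bipyridyl exchange the aryl methoxymethyl ether for a triethylsilyl ether and cap the tertiary hydroxyl, giving the isolable {4-[(2R)-1-(acetyloxy)-3-{[(2Z)-2-methylbut-2-enoyl]oxy}-2-[(triethylsilyl)oxy]propan-2-yl]-3-[(triethylsilyl)oxy]phenyl}methyl (2R)-2-methylbutanoate F7. Buffered HF·pyridine, already used in step 11 on the same ester array, then frees both hydroxyls and comes back at 23. The last bond broken is Si–O by fluoride, not a C–O bond under acid.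

**Step 4.**
- What may go wrong: proton transfer from the acidic α-chloro amide to the aryllithium, or attack at the carbon bearing chlorine, in place of acylation.
- Fallback: it sets out from 4 (through 6). N-Methoxy-N-methylacetamide gives 1-[Ar]ethan-1-one F8. LiN(SiMe3)2 and Me3SiCl give trimethyl{[1-[Ar]ethenyl]oxy}silane F9. N-Chlorosuccinimide then chlorinates the enol ether and comes back at 8.

## Further compounds

F1 | step 7 | racemic 4-ethenyl-4-[2-(methoxymethoxy)-4-({[tri(propan-2-yl)silyl]oxy}methyl)phenyl]-1,3-dioxolan-2-one | C=CC1(COC(=O)O1)c1ccc(CO[Si](C(C)C)(C(C)C)C(C)C)cc1OCOC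
F2 | step 9 | (2R)-2-[2-(methoxymethoxy)-4-({[tri(propan-2-yl)silyl]oxy}methyl)phenyl]-1-[(triethylsilyl)oxy]but-3-en-2-ol | C=C[C@](O)(CO[Si](CC)(CC)CC)c1ccc(CO[Si](C(C)C)(C(C)C)C(C)C)cc1OCOC
F3 | step 9 | (2S)-2-[2-(methoxymethoxy)-4-({[tri(propan-2-yl)silyl]oxy}methyl)phenyl]-3-[(triethylsilyl)oxy]propane-1,2-diol | OC[C@](O)(CO[Si](CC)(CC)CC)c1ccc(CO[Si](C(C)C)(C(C)C)C(C)C)cc1OCOC
F4 | step 9 | (2S)-2-hydroxy-2-[2-(methoxymethoxy)-4-({[tri(propan-2-yl)silyl]oxy}methyl)phenyl]-3-[(triethylsilyl)oxy]propyl (2Z)-2-methylbut-2-enoate | C/C=C(/C)C(=O)OC[C@](O)(CO[Si](CC)(CC)CC)c1ccc(CO[Si](C(C)C)(C(C)C)C(C)C)cc1OCOC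
F5 | step 9 | (2R)-2,3-dihydroxy-2-[2-(methoxymethoxy)-4-({[tri(propan-2-yl)silyl]oxy}methyl)phenyl]propyl (2Z)-2-methylbut-2-enoate | C/C=C(/C)C(=O)OC[C@](O)(CO)c1ccc(CO[Si](C(C)C)(C(C)C)C(C)C)cc1OCOC
F6 | step 10 | (2R)-3-(acetyloxy)-2-hydroxy-2-[2-(methoxymethoxy)-4-({[tri(propan-2-yl)silyl]oxy}methyl)phenyl]propyl 2-[bis(2,2,2-trifluoroethoxy)phosphoryl]propanoate (mixture at the phosphonate carbon) | CC(C(=O)OC[C@](O)(COC(C)=O)c1ccc(CO[Si](C(C)C)(C(C)C)C(C)C)cc1OCOC)P(=O)(OCC(F)(F)F)OCC(F)(F)F
F7 | step 13 | {4-[(2R)-1-(acetyloxy)-3-{[(2Z)-2-methylbut-2-enoyl]oxy}-2-[(triethylsilyl)oxy]propan-2-yl]-3-[(triethylsilyl)oxy]phenyl}methyl (2R)-2-methylbutanoate | C/C=C(/C)C(=O)OC[C@](O[Si](CC)(CC)CC)(COC(C)=O)c1ccc(COC(=O)[C@H](C)CC)cc1O[Si](CC)(CC)CC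
F8 | step 4 | 1-[2-(methoxymethoxy)-4-({[tri(propan-2-yl)silyl]oxy}methyl)phenyl]ethan-1-one | CC(=O)c1ccc(CO[Si](C(C)C)(C(C)C)C(C)C)cc1OCOC
F9 | step 4 | trimethyl({1-[2-(methoxymethoxy)-4-({[tri(propan-2-yl)silyl]oxy}methyl)phenyl]ethenyl}oxy)silane | C=C(O[Si](C)(C)C)c1ccc(CO[Si](C(C)C)(C(C)C)C(C)C)cc1OCOC
A1 | alternative 1 | 3-({[tri(propan-2-yl)silyl]oxy}methyl)phenol | Oc1cccc(CO[Si](C(C)C)(C(C)C)C(C)C)c1
A2 | alternative 1 | ethyl 3-[(4-methoxyphenyl)methoxy]-2-oxopropanoate | CCOC(=O)C(=O)COCc1ccc(OC)cc1
A3 | alternative 1 | ethyl (2S)-2-hydroxy-2-[2-hydroxy-4-({[tri(propan-2-yl)silyl]oxy}methyl)phenyl]-3-[(4-methoxyphenyl)methoxy]propanoate | COc1ccc(COC[C@](O)(C(=O)OCC)c2ccc(CO[Si](C(C)C)(C(C)C)C(C)C)cc2O)cc1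
A4 | alternative 2 | (2R,5R)-2-tert-butyl-5-[2-(prop-2-en-1-yloxy)-4-({[tri(propan-2-yl)silyl]oxy}methyl)phenyl]-1,3-dioxolan-4-one (aryl cis to tert-butyl) | O=C1O[C@H](C(C)(C)C)O[C@@H]1c1ccc(CO[Si](C(C)C)(C(C)C)C(C)C)cc1OCC=C
A5 | alternative 2 | (2R,5S)-2-tert-butyl-5-(hydroxymethyl)-5-[2-(prop-2-en-1-yloxy)-4-({[tri(propan-2-yl)silyl]oxy}methyl)phenyl]-1,3-dioxolan-4-one (aryl cis to tert-butyl) | O=C1O[C@H](C(C)(C)C)O[C@]1(CO)c1ccc(CO[Si](C(C)C)(C(C)C)C(C)C)cc1OCC=C
A6 | alternative 3 | 2-[2-(prop-2-en-1-yloxy)-4-({[tri(propan-2-yl)silyl]oxy}methyl)phenyl]propane-1,2,3-triol | OCC(O)(CO)c1ccc(CO[Si](C(C)C)(C(C)C)C(C)C)cc1OCC=C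
A7 | alternative 3 | (2S)-2,3-dihydroxy-2-[2-(prop-2-en-1-yloxy)-4-({[tri(propan-2-yl)silyl]oxy}methyl)phenyl]propyl acetate | OC[C@](O)(COC(C)=O)c1ccc(CO[Si](C(C)C)(C(C)C)C(C)C)cc1OCC=C
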